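**Assumptions (one line each)**
- Stereochemistry read from the target SMILES: (2R,3S) for the 4'-OMe unit, which is 2,3-trans, and (2''R,3''R) for the 4''-OH unit, which is 2,3-cis.
- (2R)-Isosakuranetin is bought as a single enantiomer and apigenin as an achiral commercial material.

## Retrosynthetic overview
1. Sikokianin B (7) comes from the tri-O-benzyl biflavanone 6 by hydrogenolysis.
2. The C3–C3'' bond of 6 is made by a photoredox reductive coupling. The flavanon-3-yl radical from 3-bromoflavanone 3 adds to C3'' of flavone 5, and HAT at C2'' gives the 2'',3''-cis ring.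
3. Bromide 3 comes from 7-O-benzyl-(2R)-isosakuranetin, which supplies the only purchased stereocentre (C2). Flavone 5 comes from apigenin.
4. Both chromanone rings already exist in the starting materials, so no ring is formed in the route.

## Route

**Step 1**
Reactants: 1, (2R)-isosakuranetin [(2R)-5,7-dihydroxy-2-(4-methoxyphenyl)chroman-4-one]
Product: 2, (2R)-7-(benzyloxy)-5-hydroxy-2-(4-methoxyphenyl)chroman-4-one
Conditions: BnBr (1.05 equiv), KHCO3, DMF, 25 °C, 16 h
Reagents that add atoms: benzyl bromide, BrCc1ccccc1
Why: Williamson etherification is selective for the acidic 7-OH because the 5-OH is locked in a hydrogen bond to C4=O. The mild base at room temperature avoids retro-oxa-Michael racemisation of C2.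

**Step 2**
Reactants: 2
Product: 3, (2S,3S)-3-bromo-7-(benzyloxy)-5-hydroxy-2-(4-methoxyphenyl)chroman-4-one (2,3-trans)
Conditions: CuBr2 (2.2 equiv), EtOAc/CHCl3 1:1, 50 °C, 4 h
Reagents that add atoms: copper(II) bromide, Br[Cu]Br
Why: Cu(II)-mediated α-bromination of a ketone through its enol. The C3 configuration of the bromide is irrelevant because it is destroyed on radical formation, and C2 is untouched.

**Step 3**
Reactants: 4, apigenin (5,7-dihydroxy-2-(4-hydroxyphenyl)chromen-4-one)
Product: 5, 7-(benzyloxy)-2-[4-(benzyloxy)phenyl]-5-hydroxychromen-4-one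
Conditions: BnBr (2.3 equiv), K2CO3, DMF, 60 °C, 6 h
Reagents that add atoms: benzyl bromide, BrCc1ccccc1
Why: Double Williamson etherification of the 7-OH and 4'-OH. The chelated 5-OH stays free.

**Step 4 (key photochemical step)**
Reactants: 3 (1.0 equiv) and 5 (3.0 equiv)
Product: 6, (2R,3S)-7-(benzyloxy)-5-hydroxy-2-(4-methoxyphenyl)-3-[(2R,3R)-7-(benzyloxy)-2-(4-benzyloxyphenyl)-5-hydroxy-4-oxochroman-3-yl]chroman-4-one
Conditions: fac-Ir(ppy)3 (2 mol%), Hantzsch ester (1.5 equiv), DMSO (0.1 M), blue LEDs (455 nm), 25 °C, 24 h; then flash chromatography/prep-HPLC to remove the minor diastereomers and recover excess 5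
Reagents that add atoms: none
Why: Proposed new method: excited Ir(ppy)3 reduces the C–Br bond of 3 to the electrophilic flavanon-3-yl radical, which is polarity-matched to add to C3 of flavone 5, the nucleophilic enol-ether carbon of the chromone. This gives a tertiary benzylic α-oxy radical at C2'', and HAT from Hantzsch ester (oxidised Ir(IV) is reduced by the ester) completes a net reductive hydroalkylation of the C2=C3 bond. The closest known reaction types are photoredox Giese/ATRA additions of α-bromocarbonyl radicals to enol ethers and reductive alkene hydroalkylation, but neither has been shown at C3 of a flavone. Stereochemistry is set as follows: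
- The radical couples anti to the 2-aryl group, giving the trans (3S) unit, which is also the thermodynamic isomer.
- The C3''–C3 bond is pseudo-axial in the C2'' radical because of A(1,2) strain with the aryl group. H is delivered anti to it, so the 2'',3''-ring is cis.
- The (2R) stereocentre of the radical partner selects the flavone face, favouring (2''R,3''R) over (2''S,3''S). The minor diastereomers are removed chromatographically.

**Step 5**
Reactants: 6
Product: 7, sikokianin B
Conditions: H2 (1 atm), 10% Pd/C, THF/EtOH 1:1, 25 °C, 3 h
Reagents that add atoms: none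
Why: Catalytic hydrogenolysis removes all three O-benzyl groups (as toluene) under neutral conditions, so the kinetic cis 2'',3'' centres are not epimerised. The OMe, the ketones and the benzylic C2–O bonds survive.

## Compound list
1 | (2R)-isosakuranetin | COc1ccc([C@H]2CC(=O)c3c(O)cc(O)cc3O2)cc1 | starting material
2 | (2R)-7-O-benzylisosakuranetin | COc1ccc([C@H]2CC(=O)c3c(O)cc(OCc4ccccc4)cc3O2)cc1 | intermediate
3 | (2S,3S)-3-bromo-7-O-benzylisosakuranetin | COc1ccc([C@@H]2Oc3cc(OCc4ccccc4)cc(O)c3C(=O)[C@H]2Br)cc1 | intermediate
4 | apigenin | O=c1cc(-c2ccc(O)cc2)oc2cc(O)cc(O)c12 | starting material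
5 | 4',7-di-O-benzylapigenin | O=c1cc(-c2ccc(OCc3ccccc3)cc2)oc2cc(OCc3ccccc3)cc(O)c12 | intermediate
6 | tri-O-benzyl biflavanone | COc1ccc([C@@H]2Oc3cc(OCc4ccccc4)cc(O)c3C(=O)[C@H]2[C@H]2C(=O)c3c(O)cc(OCc4ccccc4)cc3O[C@H]2c2ccc(OCc3ccccc3)cc2)cc1 | intermediate
7 | sikokianin B | COc1ccc([C@@H]2Oc3cc(O)cc(O)c3C(=O)[C@H]2[C@H]2C(=O)c3c(O)cc(O)cc3O[C@H]2c2ccc(O)cc2)cc1 | target

## Totals
Total steps: 5. Longest linear sequence: 4 (1 → 2 → 3 → 6 → 7).

## Three steps most likely to fail
1. **Step 4 (proposed new step).** Hydrodebromination of 3 may outcompete the hindered addition to C3 of the flavone, and the diastereoselectivity may be low.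
   - Fallback (known chemistry): make the 1,4-diketone by oxidative heterocoupling of enolates. Use the TBS enol ether of 2 and the lithium enolate of 4',7-di-O-benzyl-(2R)-naringenin, a second purchased chiral unit, with Cu(II)/Fe(III) oxidant. Separate the diastereomers, then debenzylate as in step 5.
2. **Step 2.** CuBr2 may brominate the A-ring (C6/C8), racemise C2 through the chalcone, or eliminate HBr to the flavone.
   - Fallback: skip the bromide. Make the TBS enol ether of 2 (TBSOTf, Et3N) and generate the α-keto radical by photoredox oxidation (Ir[dF(CF3)ppy]2(dtbbpy)PF6), then run the same addition to 5 and reduction.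
3. **Step 5.** Pd/C may over-reduce the benzylic C2–O bond.
   - Fallback: remove the benzyl groups with BCl3 and pentamethylbenzene in CH2Cl2 at −78 °C, a Lewis-acid cleavage that leaves the OMe and stereocentres intact.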